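**Plan**

Cuts (benzyl ethers, the 5''-methyl ether and a placeholder iodine on C3'' are restored first): O1''–C2'' (pyranone of unit 2); C3''–C4'' and C4''–C4a'' (one carbonyl carbon between ring A of unit 2 and an arylacetylene); the C3'–C8'' biaryl bond; O1–C2 and C2–C3 of unit 1.
Enabling feature: without C4'', ring A of unit 2 (C4a''–C8a'') is a benzene ring with oxygen on C5'', C7'' and C8a'' and ring B of unit 1 on C8''. Its two CH carbons, C4a'' and C6'', are equivalent about the local axis through C8'' and C5''. A 2,4,6-trimethoxyphenyl group therefore supplies O1'', O5'' and the finished 7''-OMe, and it accepts C4'' at either CH position with the same result.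
Forward order: ring C of unit 1 (Claisen condensation, cyclodehydration); biaryl bond (Suzuki–Miyaura); C4'' (formylation); C3'', C2'' and ring B of unit 2 (acetylide addition, oxidation); ring C of unit 2 by ICl-induced closure, in which the methoxy oxygen on C8a'' becomes O1''; then ether cleavage and deiodination.
Stereochemistry: the target has no stereocentre. The carbinol centre made in step 7 is erased in step 8, and the biaryl axis is not controlled.

Key step: step 9

Assumption: the target is drawn without an axial descriptor and its C3'–C8'' axis has only three small, oxygen-based ortho substituents, so the axis is treated as configurationally labile and all biaryl intermediates are handled as racemic or interconverting rotamers.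

**Route**

Step 1
Reactants: 1 methyl 4-hydroxy-3-iodobenzoate
Product: 2 methyl 4-(benzyloxy)-3-iodobenzoate
Conditions: BnBr, K2CO3, DMF, rt
Reagents that add atoms: benzyl bromide BrCc1ccccc1
Why: Williamson etherification of the acidic ortho-iodophenol is fast under carbonate conditions that leave the methyl ester and the C–I bond untouched.

Step 2
Reactants: 3 2',4',6'-trihydroxyacetophenone
Product: 4 1-[2,4-bis(benzyloxy)-6-hydroxyphenyl]ethanone
Conditions: BnBr (2 equiv), K2CO3, DMF, rt to 60 °C
Reagents that add atoms: benzyl bromide BrCc1ccccc1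
Why: Williamson etherification in which the hydroxyl group hydrogen-bonded to the acetyl carbonyl is the least reactive, so two equivalents of benzyl bromide should stop at the dibenzyl ether with one free ortho phenol.

Step 3
Reactants: 4 1-[2,4-bis(benzyloxy)-6-hydroxyphenyl]ethanone; 2 methyl 4-(benzyloxy)-3-iodobenzoate
Product: 5 1-[2,4-bis(benzyloxy)-6-hydroxyphenyl]-3-[4-(benzyloxy)-3-iodophenyl]propane-1,3-dione (keto–enol mixture)
Conditions: LiN(SiMe3)2 (4 equiv), THF, −78 °C to rt; then aq HCl
Reagents that add atoms: none
Why: Crossed Claisen condensation (the intermolecular counterpart of the Baker–Venkataraman acyl transfer), in which the lithium phenoxide-enolate of 4 is C-acylated by the non-enolisable ester 2 and deprotonation of the resulting 1,3-diketone drives the equilibrium forward.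

Step 4
Reactants: 5 1-[2,4-bis(benzyloxy)-6-hydroxyphenyl]-3-[4-(benzyloxy)-3-iodophenyl]propane-1,3-dione
Product: 6 5,7-bis(benzyloxy)-2-[4-(benzyloxy)-3-iodophenyl]-4H-chromen-4-one (3'-iodo-tri-O-benzylapigenin)
Conditions: NaOAc, AcOH, reflux
Reagents that add atoms: none
Why: Cyclodehydration of an o-hydroxyaryl 1,3-diketone (hemiketal formation at the aroyl carbonyl, then loss of water) closes ring C of unit 1, and the acetate buffer keeps the medium too weakly acidic to cleave the peri 5-O-benzyl ether.

Step 5
Reactants: 6 5,7-bis(benzyloxy)-2-[4-(benzyloxy)-3-iodophenyl]-4H-chromen-4-one; 7 2,4,6-trimethoxyphenylboronic acid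
Product: 8 5,7-bis(benzyloxy)-2-[6-(benzyloxy)-2',4',6'-trimethoxybiphenyl-3-yl]-4H-chromen-4-one
Conditions: Pd(OAc)2 (5 mol %), SPhos (10 mol %), K3PO4, toluene/H2O, 80 °C, 7 (2 equiv) added in portions
Reagents that add atoms: none
Why: Suzuki–Miyaura coupling in which the bulky, electron-rich ligand 2-dicyclohexylphosphino-2',6'-dimethoxybiphenyl accelerates oxidative addition to zerovalent palladium, transmetalation and reductive elimination enough to form the tri-ortho-substituted biaryl before the excess boronic acid is lost to protodeboronation.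

Step 6
Reactants: 8 5,7-bis(benzyloxy)-2-[6-(benzyloxy)-2',4',6'-trimethoxybiphenyl-3-yl]-4H-chromen-4-one
Product: 10 3-{2-(benzyloxy)-5-[5,7-bis(benzyloxy)-4-oxo-4H-chromen-2-yl]phenyl}-2,4,6-trimethoxybenzaldehyde, via dimethyliminium chloride 9 (not isolated)
Conditions: POCl3, DMF, 0 °C to rt; then aq NaOAc
Reagents that add atoms: N,N-dimethylformamide CN(C)C=O; water O
Why: Vilsmeier–Haack formylation, in which the two equivalent CH positions of the trimethoxyphenyl ring are each activated by three alkoxy groups and react far faster than ring A of unit 1 (deactivated by its chromone carbonyl), while the first formyl group prevents a second substitution.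

Step 7
Reactants: 10 3-{2-(benzyloxy)-5-[5,7-bis(benzyloxy)-4-oxo-4H-chromen-2-yl]phenyl}-2,4,6-trimethoxybenzaldehyde; 11 1-(benzyloxy)-4-ethynylbenzene
Product: 13 5,7-bis(benzyloxy)-2-[4-(benzyloxy)-3-(3-{3-[4-(benzyloxy)phenyl]-1-hydroxyprop-2-yn-1-yl}-2,4,6-trimethoxyphenyl)phenyl]-4H-chromen-4-one (racemic carbinol), via lithium acetylide 12 (not isolated)
Conditions: 11, n-BuLi, THF, −78 °C; then 10, −78 to 0 °C; then aq NH4Cl
Reagents that add atoms: none
Why: 1,2-Addition of a lithium acetylide to an aldehyde, which at low temperature is far more electrophilic than the vinylogous-ester carbonyl of the flavone; the new carbinol centre forms without control as a racemate, which does not matter because step 8 removes it.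

Step 8
Reactants: 13 propargylic alcohol of step 7
Product: 14 5,7-bis(benzyloxy)-2-[4-(benzyloxy)-3-(3-{3-[4-(benzyloxy)phenyl]prop-2-ynoyl}-2,4,6-trimethoxyphenyl)phenyl]-4H-chromen-4-one (3-aryl-2,4,6-trimethoxyphenyl arylethynyl ketone)
Conditions: activated MnO2, CH2Cl2, rt
Reagents that add atoms: none
Why: MnO2 oxidation of a doubly activated (benzylic and propargylic) alcohol runs under neutral conditions, which avoids ionisation of this acid-sensitive carbinol and leaves the benzyl ethers and the flavone alone.

Step 9
Reactants: 14 3-aryl-2,4,6-trimethoxyphenyl arylethynyl ketone of step 8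
Product: 16 8-{2-(benzyloxy)-5-[5,7-bis(benzyloxy)-4-oxo-4H-chromen-2-yl]phenyl}-2-[4-(benzyloxy)phenyl]-3-iodo-5,7-dimethoxy-4H-chromen-4-one, via methyloxonium chloride 15 (not isolated)
Conditions: ICl (1.2 equiv), CH2Cl2, −78 °C
Reagents that add atoms: iodine monochloride ClI
Why: ICl transfers an iodine cation to the triple bond, positive charge builds at C2'' (benzylic to the 4-benzyloxyphenyl donor and β to the carbonyl), the methoxy oxygen on C8a'' adds there anti to iodine to give oxonium ion 15, and chloride then removes the methyl group by SN2, so that O1''–C2'' and C3''–I are formed. The closest known reaction type is the ICl-induced iodocyclisation of 2-methoxyaryl alkynones to 3-iodochromones. The one ring formed, the pyranone of unit 2, closes 6-endo-dig, because 5-exo-dig attack at C3'' would place the developing charge next to the carbonyl group. No stereocentre is created. The step needs the oxygen flanked by ring B of unit 1 and the acyl group to react in preference to the other ortho methoxy oxygen: the flanked methoxy group cannot lie in the plane of ring A, so its lone pairs are poorly conjugated and more nucleophilic, and as the carbonyl turns into the ring plane during closure it meets an unhindered 5''-methoxy group that can direct its methyl toward C6''–H, whereas the alternative closure would press the buttressed methoxy group against the peri carbonyl. Addition and demethylation should thus both favour the 8''-aryl isomer, low temperature should sharpen the preference, and any stray C–I bond placed on an electron-rich ring is erased in step 11.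

Step 10
Reactants: 16 3''-iodo-5,7,4',4'''-tetra-O-benzyl-5''-O-methyl derivative of the target
Product: 17 3''-iodo derivative of the target
Conditions: BCl3 (excess), C6HMe5, CH2Cl2, −78 to 0 °C; then H2O
Reagents that add atoms: none
Why: Lewis-acid ether cleavage, in which BCl3 ionises the four aryl benzyl ethers at low temperature while pentamethylbenzene traps the benzyl cations before they can C-benzylate the phloroglucinol-type rings, and on warming boron chelated between C4''=O and O5'' directs chloride to the peri methyl group only, the unchelated 7''-methyl ether being inert to BCl3 at 0 °C.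

Step 11
Reactants: 17 3''-iodo derivative of the target
Product: 18 target
Conditions: H2 (1 atm), 10% Pd/C, NaOAc, MeOH/THF, rt
Reagents that add atoms: none
Why: Palladium-catalysed hydrogenolysis (hydrodehalogenation) of the weak C3''–I bond is much faster than reduction of the flavone C2–C3 double bonds, NaOAc takes up the HI that would otherwise poison the catalyst, and any aryl iodide introduced adventitiously in step 9 is removed as well.

**Compound list**

1 | methyl 4-hydroxy-3-iodobenzoate | COC(=O)c1ccc(O)c(I)c1 | starting material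
2 | methyl 4-(benzyloxy)-3-iodobenzoate | COC(=O)c1ccc(OCc2ccccc2)c(I)c1 | intermediate
3 | 2',4',6'-trihydroxyacetophenone | CC(=O)c1c(O)cc(O)cc1O | starting material
4 | 1-[2,4-bis(benzyloxy)-6-hydroxyphenyl]ethanone | CC(=O)c1c(O)cc(OCc2ccccc2)cc1OCc1ccccc1 | intermediate
5 | 1-[2,4-bis(benzyloxy)-6-hydroxyphenyl]-3-[4-(benzyloxy)-3-iodophenyl]propane-1,3-dione | O=C(CC(=O)c1ccc(OCc2ccccc2)c(I)c1)c1c(O)cc(OCc2ccccc2)cc1OCc1ccccc1 | intermediate
6 | 5,7-bis(benzyloxy)-2-[4-(benzyloxy)-3-iodophenyl]-4H-chromen-4-one | O=c1cc(-c2ccc(OCc3ccccc3)c(I)c2)oc2cc(OCc3ccccc3)cc(OCc3ccccc3)c12 | intermediate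
7 | 2,4,6-trimethoxyphenylboronic acid | COc1cc(OC)c(B(O)O)c(OC)c1 | starting material
8 | 5,7-bis(benzyloxy)-2-[6-(benzyloxy)-2',4',6'-trimethoxybiphenyl-3-yl]-4H-chromen-4-one | COc1cc(OC)c(-c2cc(-c3cc(=O)c4c(OCc5ccccc5)cc(OCc5ccccc5)cc4o3)ccc2OCc2ccccc2)c(OC)c1 | intermediate
9 | N,N-dimethyliminium chloride of aldehyde 10 (ArCH=NMe2+ Cl−) | COc1cc(OC)c(C=[N+](C)C)c(OC)c1-c1cc(-c2cc(=O)c3c(OCc4ccccc4)cc(OCc4ccccc4)cc3o2)ccc1OCc1ccccc1.[Cl-] | intermediate
10 | 3-{2-(benzyloxy)-5-[5,7-bis(benzyloxy)-4-oxo-4H-chromen-2-yl]phenyl}-2,4,6-trimethoxybenzaldehyde | COc1cc(OC)c(C=O)c(OC)c1-c1cc(-c2cc(=O)c3c(OCc4ccccc4)cc(OCc4ccccc4)cc3o2)ccc1OCc1ccccc1 | intermediate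
11 | 1-(benzyloxy)-4-ethynylbenzene | C#Cc1ccc(OCc2ccccc2)cc1 | starting material
12 | lithium [4-(benzyloxy)phenyl]acetylide | [Li]C#Cc1ccc(OCc2ccccc2)cc1 | intermediate
13 | propargylic alcohol, racemic at the carbinol carbon | COc1cc(OC)c(C(O)C#Cc2ccc(OCc3ccccc3)cc2)c(OC)c1-c1cc(-c2cc(=O)c3c(OCc4ccccc4)cc(OCc4ccccc4)cc3o2)ccc1OCc1ccccc1 | intermediate
14 | 3-aryl-2,4,6-trimethoxyphenyl 2-[4-(benzyloxy)phenyl]ethynyl ketone carrying unit 1 | COc1cc(OC)c(C(=O)C#Cc2ccc(OCc3ccccc3)cc2)c(OC)c1-c1cc(-c2cc(=O)c3c(OCc4ccccc4)cc(OCc4ccccc4)cc3o2)ccc1OCc1ccccc1 | intermediate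
15 | O1''-methyloxonium chloride of 16 | COc1cc(OC)c2C(=O)C(I)=C(c3ccc(OCc4ccccc4)cc3)[O+](C)c2c1-c1cc(-c2cc(=O)c3c(OCc4ccccc4)cc(OCc4ccccc4)cc3o2)ccc1OCc1ccccc1.[Cl-] | intermediate
16 | 3''-iodo-5,7,4',4'''-tetra-O-benzyl-5''-O-methyl derivative of the target | COc1cc(OC)c2c(=O)c(I)c(-c3ccc(OCc4ccccc4)cc3)oc2c1-c1cc(-c2cc(=O)c3c(OCc4ccccc4)cc(OCc4ccccc4)cc3o2)ccc1OCc1ccccc1 | intermediate
17 | 3''-iodo derivative of the target | COc1cc(O)c2c(=O)c(I)c(-c3ccc(O)cc3)oc2c1-c1cc(-c2cc(=O)c3c(O)cc(O)cc3o2)ccc1O | intermediate
18 | target | COc1cc(O)c2c(=O)cc(-c3ccc(O)cc3)oc2c1-c1cc(-c2cc(=O)c3c(O)cc(O)cc3o2)ccc1O | target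

**Step count**

Total steps: 11. Longest linear sequence: 10 steps (1 → 2 → 5 → 6 → 8 → 10 → 13 → 14 → 16 → 17 → 18). Step 2 is the only side branch.

**Steps most likely to fail**

Step 9. The discrimination between the two unlike ortho methoxy oxygens rests on conformational argument only. Ring closure could run partly through the unflanked oxygen, and plain addition of ICl across the triple bond could compete. The two possible isomers could be told apart by NOE, because the lone proton of ring A of unit 2 lies between two methoxy groups only in the 8''-aryl isomer.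

The fallback gives up ring construction on the biaryl and joins two finished flavones, so that a C8-selective iodination fixes the site of the biaryl bond. It sets out from 6 and comes back to the route at 18.
- Miyaura borylation of 6 (B2pin2, PdCl2(dppf), KOAc, dioxane, 90 °C) would give the 3'-pinacolboronate of tri-O-benzylapigenin F1.
- Separately, Claisen–Schmidt condensation of commercial 2'-hydroxy-4',6'-dimethoxyacetophenone with 4-(benzyloxy)benzaldehyde (KOH, EtOH) would give the 2'-hydroxychalcone F2.
- Catalytic I2 in DMSO at 130 °C would cyclise and oxidise it to 4'-O-benzyl-5,7-di-O-methylapigenin F3.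
- I2 with CF3CO2Ag in CH2Cl2 would iodinate the fully etherified ring A at C8 to give the 8-iodoflavone F4.
- Suzuki–Miyaura coupling of the two halves (Pd(OAc)2, SPhos, K3PO4, toluene/H2O) would give the iodine-free 5,7,4',4'''-tetra-O-benzyl-5''-O-methyl derivative of the target, F5.
- Under the conditions of step 10 this compound would lose its four benzyl groups and the chelated methyl group and arrive at 18.

Step 5. Protodeboronation of the electron-rich, di-ortho-substituted boronic acid may outpace transmetalation in the crowded coupling. The fallback replaces the boron nucleophile by a zinc nucleophile under anhydrous conditions (Negishi coupling). It sets out from 6 and comes back at 8. Commercial 1,3,5-trimethoxybenzene would be lithiated between two methoxy groups (n-BuLi, THF, 0 °C) to 2,4,6-trimethoxyphenyllithium F6. This would be transmetalated with ZnCl2 to (2,4,6-trimethoxyphenyl)zinc chloride F7 and coupled with 6 (Pd(OAc)2, SPhos, THF, 60 °C). The arylzinc reagent should tolerate the flavone carbonyl.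

Step 10. Five ether cleavages are asked of one operation. Three things could go wrong:
- Benzyl cations that escape the scavenger could C-benzylate the electron-rich rings.
- Precipitating boron aryloxides could stall the chelation-directed demethylation.
- Prolonged warming could start to remove the 7''-methyl ether.

The fallback separates the tasks and never generates benzyl cations. It sets out from 16 and comes back at 18. Hydrogenolysis of 16 (H2, 10% Pd/C, NaOAc, THF/MeOH) would remove all benzyl groups and the iodine together to give the 5''-O-methyl derivative of the target, F8. A single chelation-controlled demethylation in a solvent that dissolves the polyphenol (AlCl3, MeCN, reflux; then aq HCl) would then cleave only the peri 5''-methyl ether.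

**Further compounds**

F1 | step 9 | 5,7-bis(benzyloxy)-2-[4-(benzyloxy)-3-(4,4,5,5-tetramethyl-1,3,2-dioxaborolan-2-yl)phenyl]-4H-chromen-4-one | CC1(C)OB(OC1(C)C)c1cc(-c2cc(=O)c3c(OCc4ccccc4)cc(OCc4ccccc4)cc3o2)ccc1OCc1ccccc1
F2 | step 9 | (E)-3-[4-(benzyloxy)phenyl]-1-(2-hydroxy-4,6-dimethoxyphenyl)prop-2-en-1-one | COc1cc(O)c(C(=O)/C=C/c2ccc(OCc3ccccc3)cc2)c(OC)c1
F3 | step 9 | 2-[4-(benzyloxy)phenyl]-5,7-dimethoxy-4H-chromen-4-one | COc1cc(OC)c2c(=O)cc(-c3ccc(OCc4ccccc4)cc3)oc2c1
F4 | step 9 | 2-[4-(benzyloxy)phenyl]-8-iodo-5,7-dimethoxy-4H-chromen-4-one | COc1cc(OC)c2c(=O)cc(-c3ccc(OCc4ccccc4)cc3)oc2c1I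
F5 | step 9 | 5,7,4',4'''-tetra-O-benzyl-5''-O-methyl derivative of the target | COc1cc(OC)c2c(=O)cc(-c3ccc(OCc4ccccc4)cc3)oc2c1-c1cc(-c2cc(=O)c3c(OCc4ccccc4)cc(OCc4ccccc4)cc3o2)ccc1OCc1ccccc1
F6 | step 5 | 2,4,6-trimethoxyphenyllithium | COc1cc(OC)c([Li])c(OC)c1
F7 | step 5 | (2,4,6-trimethoxyphenyl)zinc chloride | COc1cc(OC)c([Zn]Cl)c(OC)c1
F8 | step 10 | 5''-O-methyl derivative of the target | COc1cc(OC)c2c(=O)cc(-c3ccc(O)cc3)oc2c1-c1cc(-c2cc(=O)c3c(O)cc(O)cc3o2)ccc1O
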